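## Retrosynthetic overview
1. The γ-pyrone is the last ring formed. It comes from 6-endo cyclisation of a 2-alkynoylcyclohexanone, and one acid step then removes three MOM groups and one acetonide.
2. The key disconnection is C4–C4a. It is made by a late boron aldol between a protected tetraoxygenated cyclohexanone (C4a–C8a, all four stereocentres) and a 5-arylpent-2-ynal (C2–C4, ethylene bridge, arene).
3. In the cyclohexanone, the carbocycle is formed first, by ring-closing metathesis. C7/C8 come from a Brown alkoxyallylboration of acrolein, C8a/C4a/C5 from a Sharpless epoxide opened with a vinyl cuprate, and the C5/C6 diol from OsO4 attacking anti to C7–O.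
4. The ynal comes from Negishi coupling of 5-bromo-2-methoxyphenyl acetate (from catechol) with a homopropargylzinc reagent (from but-3-yn-1-ol), followed by formylation with DMF.
5. Ring order: arene (bought), carbocycle, dioxolane (protecting group), pyrone.

Assumption: the chromone numbering of the target (C2–C4, C4a, C5–C8, C8a) is used to label positions in all intermediates. The target is (5S,6S,7R,8S), with 5,6-cis, 6,7-trans and 7,8-trans relationships.

## Fragment 1: cyclohexanone 14

Step 1
Reactants: 1 prop-2-en-1-ol (allyl alcohol)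
Product: 2 3-(methoxymethoxy)prop-1-ene
Conditions: MOMCl, i-Pr2NEt, CH2Cl2, 0 °C to rt
Reagents that add atoms: chloromethyl methyl ether, COCCl
Why: O-alkylation of the alcohol by the oxocarbenium-like chloromethyl ether (MOM protection) gives the ether needed for chelation-controlled allylic lithiation, and no stereocentre is formed.

Step 2
Reactants: 2 3-(methoxymethoxy)prop-1-ene; 3 prop-2-enal (acrolein)
Product: 7 (3R,4R)-4-(methoxymethoxy)hexa-1,5-dien-3-ol, via lithiated allyl ether 4 (not isolated), via Z-alkoxyallylborane 5 (not isolated), via homoallyl borinate 6 (not isolated)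
Conditions: s-BuLi, THF, −78 °C; (−)-Ipc2BOMe, −78 °C; BF3·OEt2, then 3, −78 °C to rt; NaOH, 30% H2O2
Reagents that add atoms: none
Why: In this Brown asymmetric alkoxyallylboration the Z-borane reacts through a closed chair transition state to give the syn (threo) diol pattern, and the isopinocampheyl groups derived from (+)-α-pinene select the aldehyde face that gives (3R,4R), which sets C8 (carbinol) and C7 (OMOM).

Step 3
Reactants: 7 (3R,4R)-4-(methoxymethoxy)hexa-1,5-dien-3-ol
Product: 8 (1S,2R)-2-(methoxymethoxy)-1-[(2R)-oxiran-2-yl]but-3-en-1-ol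
Conditions: Ti(OiPr)4 (0.3 equiv), L-(+)-DIPT (0.36 equiv), t-BuOOH (decane), 4 Å MS, CH2Cl2, −20 °C
Reagents that add atoms: tert-butyl hydroperoxide, CC(C)(C)OO
Why: In this Sharpless asymmetric epoxidation only the alkene of the free allylic alcohol is delivered oxygen, and L-(+)-tartrate is matched with this carbinol (the fast-reacting sense of the kinetic-resolution rule), so it gives the erythro (2R)-epoxide, raises the ee, and creates a C8a centre that is oxidised away in step 9.

Step 4
Reactants: 8 (1S,2R)-2-(methoxymethoxy)-1-[(2R)-oxiran-2-yl]but-3-en-1-ol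
Product: 9 (2R)-2-[(1S,2R)-1,2-bis(methoxymethoxy)but-3-en-1-yl]oxirane
Conditions: MOMCl, i-Pr2NEt, CH2Cl2, 0 °C to rt
Reagents that add atoms: chloromethyl methyl ether, COCCl
Why: MOM protection under weakly basic conditions avoids Payne rearrangement, and an acetal cannot migrate to the neighbouring alkoxide formed in step 5 as a silyl group could.

Step 5
Reactants: 9 (2R)-2-[(1S,2R)-1,2-bis(methoxymethoxy)but-3-en-1-yl]oxirane
Product: 10 (4R,5R,6R)-5,6-bis(methoxymethoxy)octa-1,7-dien-4-ol
Conditions: vinylmagnesium bromide, CuI (20 mol %), THF, −40 to −20 °C; aq. NH4Cl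
Reagents that add atoms: vinylmagnesium bromide, C=C[Mg]Br
Why: Copper-catalysed Grignard opening (SN2) occurs at the unhindered terminal epoxide carbon, which becomes C4a, so it adds C5 and leaves every stereocentre untouched.

Step 6
Reactants: 10 (4R,5R,6R)-5,6-bis(methoxymethoxy)octa-1,7-dien-4-ol
Product: 11 (1R,5R,6R)-5,6-bis(methoxymethoxy)cyclohex-3-en-1-ol
Conditions: second-generation Grubbs catalyst (3 mol %), CH2Cl2 (0.01 M), 40 °C
Reagents that add atoms: none
Why: Ring-closing metathesis of a 1,7-diene to a cyclohexene is fast and is driven by loss of ethene, it tolerates the free alcohol, and it forms the C5=C6 bond of the carbocycle.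

Step 7
Reactants: 11 (1R,5R,6R)-5,6-bis(methoxymethoxy)cyclohex-3-en-1-ol
Product: 12 (1S,2S,4R,5R,6R)-5,6-bis(methoxymethoxy)cyclohexane-1,2,4-triol
Conditions: OsO4 (3 mol %), NMO, acetone/H2O, rt
Reagents that add atoms: osmium tetroxide, O=[Os](=O)(=O)=O (oxygen carrier); N-methylmorpholine N-oxide, C[N+]1([O-])CCOCC1; water, O
Why: In this Upjohn dihydroxylation the syn addition occurs on the face anti to the allylic C7–OMOM group (Kishi rule), which is also the face of the small hydrogen-bonding homoallylic OH, so C5 and C6 are set cis to each other and trans to C7–O.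

Step 8
Reactants: 12 (1S,2S,4R,5R,6R)-5,6-bis(methoxymethoxy)cyclohexane-1,2,4-triol
Product: 13 (3aS,5R,6R,7S,7aS)-6,7-bis(methoxymethoxy)-2,2-dimethylhexahydro-1,3-benzodioxol-5-ol
Conditions: 2,2-dimethoxypropane, PPTS (cat.), CH2Cl2, rt
Reagents that add atoms: 2,2-dimethoxypropane, COC(C)(C)OC
Why: Thermodynamic transketalisation favours the cis-fused five-membered dioxolane on the C5/C6 diol over a 1,3-dioxane, which leaves only the C8a hydroxyl free.

Step 9
Reactants: 13 (3aS,5R,6R,7S,7aS)-6,7-bis(methoxymethoxy)-2,2-dimethylhexahydro-1,3-benzodioxol-5-ol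
Product: 14 (3aS,6S,7R,7aS)-6,7-bis(methoxymethoxy)-2,2-dimethylhexahydro-1,3-benzodioxol-5-one
Conditions: Dess–Martin periodinane, CH2Cl2, 0 °C to rt
Reagents that add atoms: none
Why: Dess–Martin oxidation is base-free, so the α-alkoxy centre C8 is not epimerised and the β-oxygen at C5 is not eliminated.

## Fragment 2: homopropargyl iodide 18

Step 10
Reactants: 15 but-3-yn-1-ol
Product: 17 4-(trimethylsilyl)but-3-yn-1-ol, via bis-silyl ether 16 (not isolated)
Conditions: n-BuLi (2.1 equiv), THF, −78 °C; TMSCl (2.2 equiv), to rt; 1 M aq. HCl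
Reagents that add atoms: chlorotrimethylsilane, C[Si](C)(C)Cl
Why: Silylation of the alkoxide/acetylide dianion followed by selective acid hydrolysis of the labile O–Si bond masks the terminal alkyne for the organozinc step.

Step 11
Reactants: 17 4-(trimethylsilyl)but-3-yn-1-ol
Product: 18 (4-iodobut-1-yn-1-yl)trimethylsilane
Conditions: I2, PPh3, imidazole, CH2Cl2, 0 °C to rt
Reagents that add atoms: iodine, II
Why: Appel-type (Garegg–Samuelsson) iodination converts the primary alcohol into the iodide by SN2 displacement of the alkoxyphosphonium ion.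

## Fragment 3: ynal 29

Step 12
Reactants: 19 benzene-1,2-diol (catechol)
Product: 20 2-methoxyphenol
Conditions: MeI (1.0 equiv), K2CO3 (1.0 equiv), acetone, reflux
Reagents that add atoms: iodomethane, CI
Why: Williamson mono-O-methylation with one equivalent of base and electrophile gives mainly the monoether, which is separated from the diether and catechol by extraction and distillation.

Step 13
Reactants: 20 2-methoxyphenol
Product: 21 2-methoxyphenyl acetate
Conditions: Ac2O, pyridine, rt
Reagents that add atoms: acetic anhydride, CC(=O)OC(C)=O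
Why: Acetylation weakens the directing power of the phenolic oxygen so that the methoxy group controls the next substitution.

Step 14
Reactants: 21 2-methoxyphenyl acetate
Product: 22 5-bromo-2-methoxyphenyl acetate
Conditions: NBS, MeCN, rt
Reagents that add atoms: N-bromosuccinimide, O=C1CCC(=O)N1Br
Why: Electrophilic aromatic bromination takes place para to the stronger donor OMe, which gives the 3-oxy-4-methoxy (isovanillyl) substitution pattern of the target.

Step 15
Reactants: 18 (4-iodobut-1-yn-1-yl)trimethylsilane; 22 5-bromo-2-methoxyphenyl acetate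
Product: 24 2-methoxy-5-[4-(trimethylsilyl)but-3-yn-1-yl]phenyl acetate, via homopropargylzinc iodide 23 (not isolated)
Conditions: 18, Zn dust (activated by 1,2-dibromoethane and TMSCl, cat.), THF, 40 °C; then 22, Pd(OAc)2 (2 mol %), SPhos (4 mol %), THF, 45 °C
Reagents that add atoms: none
Why: In this Negishi cross-coupling the bulky electron-rich phosphine makes reductive elimination of the primary alkyl group faster than β-hydride elimination, and the mild organozinc tolerates the acetate and the silylalkyne.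

Step 16
Reactants: 24 2-methoxy-5-[4-(trimethylsilyl)but-3-yn-1-yl]phenyl acetate
Product: 25 5-(but-3-yn-1-yl)-2-methoxyphenol
Conditions: K2CO3 (cat.), MeOH, rt
Reagents that add atoms: none
Why: Methoxide-catalysed transesterification and protodesilylation remove the acetate and the alkynyl silane in one operation.

Step 17
Reactants: 25 5-(but-3-yn-1-yl)-2-methoxyphenol
Product: 26 4-(but-3-yn-1-yl)-1-methoxy-2-(methoxymethoxy)benzene
Conditions: MOMCl, i-Pr2NEt, CH2Cl2, 0 °C to rt
Reagents that add atoms: chloromethyl methyl ether, COCCl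
Why: MOM protection gives a phenol ether that survives n-BuLi, the boron aldol and the oxidation and falls off in the same final acid step as the other acetals.

Step 18
Reactants: 26 4-(but-3-yn-1-yl)-1-methoxy-2-(methoxymethoxy)benzene
Product: 29 5-[4-methoxy-3-(methoxymethoxy)phenyl]pent-2-ynal, via lithium acetylide 27 (not isolated), via lithium hemiaminal alkoxide 28 (not isolated)
Conditions: n-BuLi, THF, −78 °C; DMF, −78 to 0 °C; reverse quench into aq. KH2PO4, 0 °C
Reagents that add atoms: N,N-dimethylformamide, CN(C)C=O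
Why: In this formylation of the acetylide with DMF the tetrahedral adduct is stable until the buffered reverse quench, which protonates the liberated dimethylamine before it can add to the ynal.

## Union of the fragments and endgame

Step 19
Reactants: 14 (3aS,6S,7R,7aS)-6,7-bis(methoxymethoxy)-2,2-dimethylhexahydro-1,3-benzodioxol-5-one; 29 5-[4-methoxy-3-(methoxymethoxy)phenyl]pent-2-ynal
Product: 32 (3aS,6S,7R,7aS)-4-{1-hydroxy-5-[4-methoxy-3-(methoxymethoxy)phenyl]pent-2-yn-1-yl}-6,7-bis(methoxymethoxy)-2,2-dimethylhexahydro-1,3-benzodioxol-5-one (epimers at C4a and C4), via enol borinate 30 (not isolated), via boron aldolate 31 (not isolated)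
Conditions: (c-C6H11)2BCl, Et3N, Et2O, 0 °C; then 29, −78 °C; MeOH, pH 7 buffer, 30% H2O2, 0 °C
Reagents that add atoms: none
Why: In this boron-mediated aldol addition, soft enolisation takes place at the CH2 (C4a) away from the α-alkoxy carbon as with α-oxygenated ketones in Paterson aldols, the covalent enol borinate does not expel the β-oxygen at C5, and the two new centres need no control because both become sp2 in step 20.

Step 20
Reactants: 32 (3aS,6S,7R,7aS)-4-{1-hydroxy-5-[4-methoxy-3-(methoxymethoxy)phenyl]pent-2-yn-1-yl}-6,7-bis(methoxymethoxy)-2,2-dimethylhexahydro-1,3-benzodioxol-5-one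
Product: 34 (5S,6S,7R,8S)-5,6-(isopropylidenedioxy)-7,8-bis(methoxymethoxy)-2-{2-[4-methoxy-3-(methoxymethoxy)phenyl]ethyl}-5,6,7,8-tetrahydro-4H-chromen-4-one, via ynedione 33 (not isolated)
Conditions: Dess–Martin periodinane (1.2 equiv), CH2Cl2, 0 °C to rt; aqueous wash; crude 33, DMAP (20 mol %), MeCN, rt
Reagents that add atoms: none
Why: Dess–Martin oxidation gives the enolised 2-alkynoyl ketone, whose C8a enol oxygen closes the γ-pyrone by a DMAP-catalysed 6-endo-dig oxa-Michael addition at the electrophilic β-alkyne carbon, and C5–C8 are not involved.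

Step 21
Reactants: 34 (5S,6S,7R,8S)-5,6-(isopropylidenedioxy)-7,8-bis(methoxymethoxy)-2-{2-[4-methoxy-3-(methoxymethoxy)phenyl]ethyl}-5,6,7,8-tetrahydro-4H-chromen-4-one
Product: 35 (5S,6S,7R,8S)-5,6,7,8-tetrahydroxy-2-[2-(3-hydroxy-4-methoxyphenyl)ethyl]-5,6,7,8-tetrahydro-4H-chromen-4-one (target)
Conditions: 3 M aq. HCl (cat.), THF, 40 °C
Reagents that add atoms: none
Why: Acid-catalysed acetal hydrolysis breaks only the O–CH2 and O–CMe2 bonds, so every ring C–O bond and its configuration are retained.

## Compound list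
1 | prop-2-en-1-ol | C=CCO | starting material
2 | 3-(methoxymethoxy)prop-1-ene | C=CCOCOC | intermediate
3 | prop-2-enal | C=CC=O | starting material
4 | (Z)-3-(methoxymethoxy)allyllithium | [Li]C/C=C\OCOC | intermediate
5 | [(Z)-3-(methoxymethoxy)allyl]diisopinocampheylborane (Ipc from (+)-α-pinene) | COCO/C=C\CB([C@@H]1C[C@@H]2C[C@H]([C@H]1C)C2(C)C)[C@@H]1C[C@@H]2C[C@H]([C@H]1C)C2(C)C | intermediate
6 | (3R,4R)-4-(methoxymethoxy)hexa-1,5-dien-3-yl diisopinocampheylborinate | C=C[C@@H](OB([C@@H]1C[C@@H]2C[C@H]([C@H]1C)C2(C)C)[C@@H]1C[C@@H]2C[C@H]([C@H]1C)C2(C)C)[C@H](OCOC)C=C | intermediate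
7 | (3R,4R)-4-(methoxymethoxy)hexa-1,5-dien-3-ol | C=C[C@@H](O)[C@H](OCOC)C=C | intermediate
8 | (1S,2R)-2-(methoxymethoxy)-1-[(2R)-oxiran-2-yl]but-3-en-1-ol | C1O[C@H]1[C@@H](O)[C@H](OCOC)C=C | intermediate
9 | (2R)-2-[(1S,2R)-1,2-bis(methoxymethoxy)but-3-en-1-yl]oxirane | C1O[C@H]1[C@@H](OCOC)[C@H](OCOC)C=C | intermediate
10 | (4R,5R,6R)-5,6-bis(methoxymethoxy)octa-1,7-dien-4-ol | C=CC[C@@H](O)[C@@H](OCOC)[C@H](OCOC)C=C | intermediate
11 | (1R,5R,6R)-5,6-bis(methoxymethoxy)cyclohex-3-en-1-ol | O[C@H]1[C@@H](OCOC)[C@H](OCOC)C=CC1 | intermediate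
12 | (1S,2S,4R,5R,6R)-5,6-bis(methoxymethoxy)cyclohexane-1,2,4-triol | O[C@H]1[C@@H](OCOC)[C@H](OCOC)[C@@H](O)[C@@H](O)C1 | intermediate
13 | (3aS,5R,6R,7S,7aS)-6,7-bis(methoxymethoxy)-2,2-dimethylhexahydro-1,3-benzodioxol-5-ol | O[C@H]1[C@@H](OCOC)[C@H](OCOC)[C@H]2OC(C)(C)O[C@H]2C1 | intermediate
14 | (3aS,6S,7R,7aS)-6,7-bis(methoxymethoxy)-2,2-dimethylhexahydro-1,3-benzodioxol-5-one | O=C1[C@@H](OCOC)[C@H](OCOC)[C@H]2OC(C)(C)O[C@H]2C1 | intermediate
15 | but-3-yn-1-ol | C#CCCO | starting material
16 | trimethyl{[4-(trimethylsilyl)but-3-yn-1-yl]oxy}silane | C[Si](C)(C)C#CCCO[Si](C)(C)C | intermediate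
17 | 4-(trimethylsilyl)but-3-yn-1-ol | C[Si](C)(C)C#CCCO | intermediate
18 | (4-iodobut-1-yn-1-yl)trimethylsilane | C[Si](C)(C)C#CCCI | intermediate
19 | benzene-1,2-diol | Oc1ccccc1O | starting material
20 | 2-methoxyphenol | COc1ccccc1O | intermediate
21 | 2-methoxyphenyl acetate | CC(=O)Oc1ccccc1OC | intermediate
22 | 5-bromo-2-methoxyphenyl acetate | CC(=O)Oc1cc(Br)ccc1OC | intermediate
23 | [4-(trimethylsilyl)but-3-yn-1-yl]zinc iodide | C[Si](C)(C)C#CCC[Zn]I | intermediate
24 | 2-methoxy-5-[4-(trimethylsilyl)but-3-yn-1-yl]phenyl acetate | CC(=O)Oc1cc(CCC#C[Si](C)(C)C)ccc1OC | intermediate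
25 | 5-(but-3-yn-1-yl)-2-methoxyphenol | Oc1cc(CCC#C)ccc1OC | intermediate
26 | 4-(but-3-yn-1-yl)-1-methoxy-2-(methoxymethoxy)benzene | COCOc1cc(CCC#C)ccc1OC | intermediate
27 | lithium acetylide of 26 | [Li]C#CCCc1ccc(OC)c(OCOC)c1 | intermediate
28 | lithium 1-(dimethylamino)-5-[4-methoxy-3-(methoxymethoxy)phenyl]pent-2-yn-1-olate | [Li]OC(N(C)C)C#CCCc1ccc(OC)c(OCOC)c1 | intermediate
29 | 5-[4-methoxy-3-(methoxymethoxy)phenyl]pent-2-ynal | O=CC#CCCc1ccc(OC)c(OCOC)c1 | intermediate
30 | dicyclohexylboron enolate of 14 (C8a=C4a enol borinate) | C1(OB(C2CCCCC2)C2CCCCC2)=C[C@@H]3OC(C)(C)O[C@@H]3[C@@H](OCOC)[C@@H]1OCOC | intermediate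
31 | dicyclohexylborinate of aldol 32 | O=C1[C@@H](OCOC)[C@H](OCOC)[C@H]2OC(C)(C)O[C@H]2C1C(OB(C3CCCCC3)C3CCCCC3)C#CCCc3ccc(OC)c(OCOC)c3 | intermediate
32 | (3aS,6S,7R,7aS)-4-{1-hydroxy-5-[4-methoxy-3-(methoxymethoxy)phenyl]pent-2-yn-1-yl}-6,7-bis(methoxymethoxy)-2,2-dimethylhexahydro-1,3-benzodioxol-5-one (epimers at C4a and C4) | O=C1[C@@H](OCOC)[C@H](OCOC)[C@H]2OC(C)(C)O[C@H]2C1C(O)C#CCCc3ccc(OC)c(OCOC)c3 | intermediate
33 | (3aS,6S,7R,7aS)-4-{5-[4-methoxy-3-(methoxymethoxy)phenyl]pent-2-ynoyl}-6,7-bis(methoxymethoxy)-2,2-dimethylhexahydro-1,3-benzodioxol-5-one (enolised at C4a) | O=C1[C@@H](OCOC)[C@H](OCOC)[C@H]2OC(C)(C)O[C@H]2C1C(=O)C#CCCc3ccc(OC)c(OCOC)c3 | intermediate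
34 | (5S,6S,7R,8S)-5,6-(isopropylidenedioxy)-7,8-bis(methoxymethoxy)-2-{2-[4-methoxy-3-(methoxymethoxy)phenyl]ethyl}-5,6,7,8-tetrahydro-4H-chromen-4-one | COc1ccc(CCc2cc(=O)c3c(o2)[C@@H](OCOC)[C@H](OCOC)[C@H]4OC(C)(C)O[C@@H]34)cc1OCOC | intermediate
35 | (5S,6S,7R,8S)-5,6,7,8-tetrahydroxy-2-[2-(3-hydroxy-4-methoxyphenyl)ethyl]-5,6,7,8-tetrahydro-4H-chromen-4-one | COc1ccc(CCc2cc(=O)c3c(o2)[C@@H](O)[C@H](O)[C@@H](O)[C@H]3O)cc1O | target

## Step count and risks
Total step count: 21.
Longest linear sequence: 12 steps (steps 1–9, then 19–21). The arene branch runs through 10 steps and the butynol branch through 9.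

**Step 19 (boron aldol).** The risks are enolisation toward C8, loss of the C5 oxygen, or a sluggish addition to a hindered enol borinate. The fallback sets out from alkyne 26 and ketone 14 and comes back to the route at ynedione 33. It makes the C4–C4a bond by acylation instead of aldol addition plus oxidation. Alkyne 26 is deprotonated with n-BuLi and carboxylated with CO2 to give 5-[4-methoxy-3-(methoxymethoxy)phenyl]pent-2-ynoic acid F1. DCC and 1H-benzotriazole convert this acid into the acyl donor 1-(1H-benzotriazol-1-yl)-5-[4-methoxy-3-(methoxymethoxy)phenyl]pent-2-yn-1-one F2. Ketone 14 is then C-acylated by F2 under soft enolisation (MgBr2·OEt2, i-Pr2NEt, CH2Cl2, rt). Under these conditions only a small equilibrium amount of magnesium enolate is present, and the product is held as a chelated magnesium diketonate. Mild acidic work-up gives 33, which continues with the DMAP part of step 20.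

**Step 20 (oxidation and pyrone closure).** The risks are over-oxidation of the 1,3-diketone, a competing 5-exo closure to an alkylidene furanone, and base-induced loss of the C5 oxygen. The fallback sets out from aldol 32 and comes back to the route at 34. Aldol 32 is oxidised as before, and the crude ynedione is treated at once with diethylamine in EtOH at rt. Conjugate addition gives the vinylogous amide (3aS,6S,7R,7aS)-4-{3-(diethylamino)-5-[4-methoxy-3-(methoxymethoxy)phenyl]pent-2-enoyl}-6,7-bis(methoxymethoxy)-2,2-dimethylhexahydro-1,3-benzodioxol-5-one F3. Warming F3 with PPTS in toluene closes the ring by addition–elimination at the amine-bearing carbon. This mode of closure can only give the six-membered pyrone 34.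

**Step 21 (global deprotection).** The two secondary MOM ethers need more acid than the acetonide, and the free tetraol could dehydrate or solvolyse at C5 while they are still being cleaved. The fallback sets out from 34 and comes back to the route at 35. It replaces hydrolysis by acetolysis followed by basic transesterification. Treatment with Ac2O and Sc(OTf)3 (5 mol %) in MeCN at 0 °C exchanges every acetal oxygen for an acetate as soon as it is freed. The product is the stable, chromatographable (5S,6S,7R,8S)-2-{2-[3-(acetyloxy)-4-methoxyphenyl]ethyl}-4-oxo-5,6,7,8-tetrahydro-4H-chromene-5,6,7,8-tetrayl tetraacetate F4. Zemplén-type methanolysis (K2CO3 cat., MeOH, 0 °C) then releases 35 without any exposure of the free polyol to acid.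

Further compounds
F1 | step 19 | 5-[4-methoxy-3-(methoxymethoxy)phenyl]pent-2-ynoic acid | OC(=O)C#CCCc1ccc(OC)c(OCOC)c1
F2 | step 19 | 1-(1H-benzotriazol-1-yl)-5-[4-methoxy-3-(methoxymethoxy)phenyl]pent-2-yn-1-one | O=C(C#CCCc1ccc(OC)c(OCOC)c1)n1nnc2ccccc12
F3 | step 20 | (3aS,6S,7R,7aS)-4-{3-(diethylamino)-5-[4-methoxy-3-(methoxymethoxy)phenyl]pent-2-enoyl}-6,7-bis(methoxymethoxy)-2,2-dimethylhexahydro-1,3-benzodioxol-5-one | O=C1[C@@H](OCOC)[C@H](OCOC)[C@H]2OC(C)(C)O[C@H]2C1C(=O)C=C(CCc3ccc(OC)c(OCOC)c3)N(CC)CC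
F4 | step 21 | (5S,6S,7R,8S)-2-{2-[3-(acetyloxy)-4-methoxyphenyl]ethyl}-4-oxo-5,6,7,8-tetrahydro-4H-chromene-5,6,7,8-tetrayl tetraacetate | COc1ccc(CCc2cc(=O)c3c(o2)[C@@H](OC(C)=O)[C@H](OC(C)=O)[C@@H](OC(C)=O)[C@H]3OC(C)=O)cc1OC(C)=O
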